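**Retrosynthetic overview**

1. Ring numbering: O1, C2 (guaiacyl), C3 (CH2O–acyl), C4 (guaiacylmethyl), C5H2. The ester is made last by a chemoselective Mitsunobu reaction on the unprotected (2R,3S,4S) triol; the O1–C2 bond is closed just before, by SN1 ring closure of an open-chain benzylic methyl ether diol.
2. Key disconnection: the C3–CH2O bond, made by a silicon-tethered 6-exo radical cyclisation with radical–polar crossover of an (iodomethyl)dimethylsilyl ether. The CH2 comes from (bromomethyl)chlorodimethylsilane, and the temporary 1-oxa-2-silacyclohexane is oxidised away (Tamao) in the same flask, which also frees both phenols.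
3. Enabling feature: O1–C5 is 1,3 to C3 (O1–C5–C4–C3), so the C5 oxygen of an open-chain precursor can carry an O–SiMe2–CH2 radical arm that reaches C3 through a six-membered chair, in which the C4 stereocentre dictates the new C3 centre. C2 bears the 4-oxygenated guaiacyl ring, so C2=C3 is a styrene that accepts the radical at C3 only and leaves an easily oxidised benzylic radical at C2, the carbon that later receives O1.
4. The homoallylic alcohol precursor (one stereocentre, the future C4) comes from Evans alkylation of an (E)-4-aryl-but-3-enoyl imide dienolate with a guaiacylmethyl bromide; both aryl units derive from vanillin.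
5. Ring order: temporary oxasilinane (formed and opened in the key step), then the tetrahydrofuran; the aromatic rings are bought.

Key step: step 9

Remark: (R)-2-methylbutanoic acid is taken as a purchasable single enantiomer. TBS = tert-butyldimethylsilyl.

**Step 1**
Reactants: 1 vanillin (4-hydroxy-3-methoxybenzaldehyde)
Product: 2 4-(tert-butyldimethylsilyloxy)-3-methoxybenzaldehyde
Conditions: TBSCl, imidazole, DMF, rt
Reagents that add atoms: tert-butyldimethylsilyl chloride, CC(C)(C)[Si](C)(C)Cl
Why: Standard imidazole-promoted silylation of the phenol; the aryl silyl ether should survive every step up to the fluoride treatment in step 9, where its removal is wanted.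

**Step 2**
Reactants: 2 4-(tert-butyldimethylsilyloxy)-3-methoxybenzaldehyde
Product: 3 [4-(tert-butyldimethylsilyloxy)-3-methoxyphenyl]methanol
Conditions: NaBH4, THF/MeOH, 0 °C
Reagents that add atoms: none
Why: Borohydride reduction of the aryl aldehyde to the benzylic alcohol, which should leave the aryl silyl ether intact at 0 °C.

**Step 3**
Reactants: 3 [4-(tert-butyldimethylsilyloxy)-3-methoxyphenyl]methanol
Product: 4 [4-(bromomethyl)-2-methoxyphenoxy](tert-butyl)dimethylsilane
Conditions: PBr3, Et2O, 0 °C
Reagents that add atoms: phosphorus tribromide, BrP(Br)Br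
Why: Substitution of the electron-rich benzylic alcohol by bromide with PBr3; the labile bromide is used at once in step 6.

**Step 4**
Reactants: 2 4-(tert-butyldimethylsilyloxy)-3-methoxybenzaldehyde; 5 (2-carboxyethyl)triphenylphosphonium bromide
Product: 6 (E)-4-[4-(tert-butyldimethylsilyloxy)-3-methoxyphenyl]but-3-enoic acid
Conditions: 5, NaHMDS (2.1 equiv), THF, 0 °C; then 2, −78 °C → rt; aq. HCl work-up
Reagents that add atoms: none
Why: Wittig olefination with the carboxylate-bearing ylide, which is expected to give mainly the E acid with aryl aldehydes and to keep the double bond in the styrene-conjugated β,γ-position; residual Z isomer is removed by crystallisation.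

**Step 5**
Reactants: 6 (E)-4-[4-(tert-butyldimethylsilyloxy)-3-methoxyphenyl]but-3-enoic acid; 7 (S)-4-benzyl-1,3-oxazolidin-2-one
Product: 8 (S)-4-benzyl-3-{(E)-4-[4-(tert-butyldimethylsilyloxy)-3-methoxyphenyl]but-3-enoyl}-1,3-oxazolidin-2-one
Conditions: PivCl, Et3N, THF, −20 °C; then 7, LiCl, −20 °C → rt
Reagents that add atoms: none
Why: N-Acylation of the Evans auxiliary through the mixed pivalic anhydride under LiCl/Et3N conditions, mild enough to keep the double bond out of conjugation with the carbonyl.

**Step 6**
Reactants: 8 (S)-4-benzyl-3-{(E)-4-[4-(tert-butyldimethylsilyloxy)-3-methoxyphenyl]but-3-enoyl}-1,3-oxazolidin-2-one; 4 [4-(bromomethyl)-2-methoxyphenoxy](tert-butyl)dimethylsilane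
Product: 9 (S)-4-benzyl-3-{(2S,3E)-2-[4-(tert-butyldimethylsilyloxy)-3-methoxybenzyl]-4-[4-(tert-butyldimethylsilyloxy)-3-methoxyphenyl]but-3-enoyl}-1,3-oxazolidin-2-one
Conditions: NaHMDS, THF, −78 °C; then 4, −78 → −45 °C; AcOH quench
Reagents that add atoms: none
Why: Evans asymmetric alkylation: the chelated (Z)-sodium dienolate should react at its α-carbon with the benzylic bromide on the face opposite the auxiliary benzyl group, which sets the (S) centre that becomes C4 of the target.

**Step 7**
Reactants: 9 the alkylated imide
Product: 10 (2S,3E)-2-[4-(tert-butyldimethylsilyloxy)-3-methoxybenzyl]-4-[4-(tert-butyldimethylsilyloxy)-3-methoxyphenyl]but-3-en-1-ol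
Conditions: LiBH4, MeOH (1.1 equiv), THF, 0 °C
Reagents that add atoms: none
Why: Reductive removal of the auxiliary with LiBH4 should give the primary alcohol without touching the styrene or the new stereocentre, and returns the oxazolidinone.

**Step 8**
Reactants: 10 the homoallylic alcohol; 11 (bromomethyl)chlorodimethylsilane
Product: 13 {[(2S,3E)-2-[4-(tert-butyldimethylsilyloxy)-3-methoxybenzyl]-4-[4-(tert-butyldimethylsilyloxy)-3-methoxyphenyl]but-3-en-1-yl]oxy}(iodomethyl)dimethylsilane, via bromomethylsilyl ether 12 (not isolated)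
Conditions: 11, Et3N, DMAP (cat.), CH2Cl2, 0 °C; solvent exchange; then NaI, acetone, rt, dark
Reagents that add atoms: (bromomethyl)chlorodimethylsilane (11), C[Si](C)(Cl)CBr; sodium iodide, [Na+].[I-]
Why: O-Silylation of the primary alcohol followed by Finkelstein exchange at the CH2 next to silicon installs the reducible C–I bond on a temporary tether; 13 is moisture-sensitive and is used directly.

**Step 9**
Reactants: 13 the (iodomethyl)dimethylsilyl ether
Product: 15 (2S,3S)-2-[(4-hydroxy-3-methoxyphenyl)(methoxy)methyl]-3-(4-hydroxy-3-methoxybenzyl)butane-1,4-diol (both epimers at the methoxy-bearing carbon), via methoxy oxasilinane 14 (not isolated)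
Conditions: fac-Ir(ppy)3 (1 mol%), 2,6-lutidine (2 equiv), MeOH (5 equiv), degassed CH2Cl2, blue LEDs, rt; evaporate; then KF, KHCO3, 30% aq. H2O2, THF/MeOH, 40 °C
Reagents that add atoms: methanol, CO; hydrogen peroxide, OO
Why: Proposed new method: photoexcited fac-Ir(ppy)3 reduces the C–I bond of 13 to an α-silyl methyl radical, which closes 6-exo-trig onto the styrene carbon that becomes C3 and leaves a benzylic radical at the future C2; the tetravalent iridium complex formed in the first electron transfer oxidises only this electron-rich benzylic radical to the 4-silyloxybenzyl cation, which methanol captures, and the Tamao oxidation then turns C–Si into C–OH with retention, frees the second primary hydroxyl and strips both aryl silyl ethers. The closest known reaction types are the silicon-tethered (Nishiyama–Stork) radical cyclisation of halomethylsilyl ethers followed by Tamao oxidation, and the photoredox radical–polar crossover oxy-alkylation of styrenes with alkyl halides in the presence of an alcohol. The only ring closed is the temporary 1-oxa-2-silacyclohexane (radical 6-exo-trig), which is opened again in the same flask; no ring of the target is closed here. The new stereocentre at the future C3 is controlled by the existing C4 centre: in the chair-like transition state the arylmethyl group is equatorial and the allylic C–H lies in the alkene plane (least allylic 1,3-strain, for either alkene geometry), which places the two side chains trans on the oxasilinane, that is CH2OH and arylmethyl cis on the later tetrahydrofuran; the methoxy-bearing carbon forms without control and is erased in step 10. The step needs 6-exo instead of 7-endo closure, secured by the aryl group on the far alkene carbon (benzylic radical), and oxidation of the cyclised radical only, secured by the 4-oxygenated aryl ring that makes this radical, and not the primary α-silyl radical, oxidisable by tetravalent iridium.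

**Step 10**
Reactants: 15 the benzylic methyl ether diol
Product: 16 [(2R,3S,4S)-2-(4-hydroxy-3-methoxyphenyl)-4-(4-hydroxy-3-methoxybenzyl)tetrahydrofuran-3-yl]methanol
Conditions: CSA (10 mol%), THF, 0 °C → rt
Reagents that add atoms: none
Why: Acid-induced SN1 cycloetherification: loss of methanol gives the 4-hydroxybenzyl cation (protonated p-quinone methide), only the hydroxyl on the C4 side chain can close a five-membered ring (the other would give an oxetane), and under these reversible conditions the aryl group should settle trans to the C3 substituent, avoiding the all-cis ring and setting C2 as R.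

**Step 11**
Reactants: 16 the tetrahydrofuran triol; 17 (R)-2-methylbutanoic acid
Product: 18 [(2R,3S,4S)-2-(4-hydroxy-3-methoxyphenyl)-4-(4-hydroxy-3-methoxybenzyl)tetrahydrofuran-3-yl]methyl (2R)-2-methylbutanoate (target, CNP0315069.1)
Conditions: 17, PPh3, DIAD, THF, 0 °C → rt
Reagents that add atoms: none
Why: Mitsunobu esterification, known to be chemoselective for alcoholic over phenolic hydroxyls when a carboxylic acid is the acidic partner; the carbinol carbon is a CH2, the α-stereocentre of the acid is not touched under these neutral conditions, and no protecting group is needed.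

**Compound list**

1 | vanillin | COc1cc(C=O)ccc1O | starting material
2 | 4-(tert-butyldimethylsilyloxy)-3-methoxybenzaldehyde | COc1cc(C=O)ccc1O[Si](C)(C)C(C)(C)C | intermediate
3 | [4-(tert-butyldimethylsilyloxy)-3-methoxyphenyl]methanol | COc1cc(CO)ccc1O[Si](C)(C)C(C)(C)C | intermediate
4 | [4-(bromomethyl)-2-methoxyphenoxy](tert-butyl)dimethylsilane | COc1cc(CBr)ccc1O[Si](C)(C)C(C)(C)C | intermediate
5 | (2-carboxyethyl)triphenylphosphonium bromide | OC(=O)CC[P+](c1ccccc1)(c1ccccc1)c1ccccc1.[Br-] | starting material
6 | (E)-4-[4-(tert-butyldimethylsilyloxy)-3-methoxyphenyl]but-3-enoic acid | COc1cc(/C=C/CC(=O)O)ccc1O[Si](C)(C)C(C)(C)C | intermediate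
7 | (S)-4-benzyl-1,3-oxazolidin-2-one | O=C1OC[C@H](Cc2ccccc2)N1 | starting material
8 | (S)-4-benzyl-3-{(E)-4-[4-(tert-butyldimethylsilyloxy)-3-methoxyphenyl]but-3-enoyl}-1,3-oxazolidin-2-one | O=C1OC[C@H](Cc2ccccc2)N1C(=O)C/C=C/c1ccc(O[Si](C)(C)C(C)(C)C)c(OC)c1 | intermediate
9 | (S)-4-benzyl-3-{(2S,3E)-2-[4-(tert-butyldimethylsilyloxy)-3-methoxybenzyl]-4-[4-(tert-butyldimethylsilyloxy)-3-methoxyphenyl]but-3-enoyl}-1,3-oxazolidin-2-one | O=C1OC[C@H](Cc2ccccc2)N1C(=O)[C@@H](Cc1ccc(O[Si](C)(C)C(C)(C)C)c(OC)c1)/C=C/c1ccc(O[Si](C)(C)C(C)(C)C)c(OC)c1 | intermediate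
10 | (2S,3E)-2-[4-(tert-butyldimethylsilyloxy)-3-methoxybenzyl]-4-[4-(tert-butyldimethylsilyloxy)-3-methoxyphenyl]but-3-en-1-ol | OC[C@@H](Cc1ccc(O[Si](C)(C)C(C)(C)C)c(OC)c1)/C=C/c1ccc(O[Si](C)(C)C(C)(C)C)c(OC)c1 | intermediate
11 | (bromomethyl)chlorodimethylsilane | C[Si](C)(Cl)CBr | starting material
12 | (bromomethyl)dimethylsilyl ether of 10 (S, E) | C[Si](C)(CBr)OC[C@@H](Cc1ccc(O[Si](C)(C)C(C)(C)C)c(OC)c1)/C=C/c1ccc(O[Si](C)(C)C(C)(C)C)c(OC)c1 | intermediate
13 | (iodomethyl)dimethylsilyl ether of 10 (S, E) | C[Si](C)(CI)OC[C@@H](Cc1ccc(O[Si](C)(C)C(C)(C)C)c(OC)c1)/C=C/c1ccc(O[Si](C)(C)C(C)(C)C)c(OC)c1 | intermediate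
14 | (4R,5S)-4-{[4-(tert-butyldimethylsilyloxy)-3-methoxyphenyl](methoxy)methyl}-5-[4-(tert-butyldimethylsilyloxy)-3-methoxybenzyl]-2,2-dimethyl-1-oxa-2-silacyclohexane, side chains trans, both epimers at the methoxy-bearing carbon | C[Si]1(C)C[C@@H](C(OC)c2ccc(O[Si](C)(C)C(C)(C)C)c(OC)c2)[C@H](Cc2ccc(O[Si](C)(C)C(C)(C)C)c(OC)c2)CO1 | intermediate
15 | (2S,3S)-2-[(4-hydroxy-3-methoxyphenyl)(methoxy)methyl]-3-(4-hydroxy-3-methoxybenzyl)butane-1,4-diol, both epimers at the methoxy-bearing carbon | OC[C@@H](C(OC)c1ccc(O)c(OC)c1)[C@H](Cc1ccc(O)c(OC)c1)CO | intermediate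
16 | [(2R,3S,4S)-2-(4-hydroxy-3-methoxyphenyl)-4-(4-hydroxy-3-methoxybenzyl)tetrahydrofuran-3-yl]methanol (2,3-trans, 3,4-cis) | OC[C@@H]1[C@H](Cc2ccc(O)c(OC)c2)CO[C@H]1c1ccc(O)c(OC)c1 | intermediate
17 | (R)-2-methylbutanoic acid | CC[C@@H](C)C(=O)O | starting material
18 | [(2R,3S,4S)-2-(4-hydroxy-3-methoxyphenyl)-4-(4-hydroxy-3-methoxybenzyl)tetrahydrofuran-3-yl]methyl (2R)-2-methylbutanoate | CC[C@@H](C)C(=O)OC[C@@H]1[C@H](Cc2ccc(O)c(OC)c2)CO[C@H]1c1ccc(O)c(OC)c1 | target

**Step count and risks**

Total steps: 11. Longest linear sequence: 9 (steps 1, 4, 5, 6, 7, 8, 9, 10, 11 from vanillin; the branch through steps 2 and 3 is equally long).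

Steps most likely to fail:

1. Step 9 (proposed new method). What may go wrong: premature solvolysis of the iodomethylsilyl tether by methanol; 1,5-hydrogen transfer from the allylic C–H to the α-silyl radical in place of ring closure; loss of a proton from the benzylic cation instead of methanol capture; or insufficient facial control in the 6-exo closure. Fallback with known chemistry, from 13 back to 16: Bu3SnH and AIBN in benzene at 80 °C (slow addition) carry out the classical reductive silicon-tethered radical cyclisation to (4S,5S)-4,5-bis[4-(tert-butyldimethylsilyloxy)-3-methoxybenzyl]-2,2-dimethyl-1-oxa-2-silacyclohexane F1. Tamao oxidation (KF, KHCO3, H2O2, THF/MeOH), again with loss of the aryl silyl groups, gives (2S,3S)-2,3-bis(4-hydroxy-3-methoxybenzyl)butane-1,4-diol F2. One equivalent of DDQ in THF at 0 °C oxidises one 4-alkylguaiacol unit to its p-quinone methide, which the hydroxyl group three carbons away closes to the tetrahydrofuran, rejoining the route at 16. F2 is C2-symmetric, so both benzylic positions lead to the same compound.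

2. Step 11. What may go wrong: loss of chemoselectivity between the primary alcohol and the two phenolic hydroxyls (O-alkylation or O-acylation of the phenols, oligomer formation). Fallback, from 16 back to 18: exhaustive Steglich acylation with an excess of 17 (DCC, DMAP, CH2Cl2) gives the tris[(2R)-2-methylbutanoate] of 16, F3. Selective aminolysis of the two aryl esters with pyrrolidine in CH2Cl2 at 0 °C, which should leave the alkyl ester, then gives 18.

3. Step 10. What may go wrong: capture of the benzylic cation by the electron-rich second aryl ring (Friedel–Crafts closure to an aryltetralin) instead of by oxygen, or incomplete equilibration to the 2,3-trans ring. Fallback, from 15 back to 16, avoiding a free cation: bromotrimethylsilane in CH2Cl2 at −20 °C exchanges the benzylic methoxy group for bromide to give (2S,3S)-2-[bromo(4-hydroxy-3-methoxyphenyl)methyl]-3-(4-hydroxy-3-methoxybenzyl)butane-1,4-diol F4 (hydroxyl groups transiently silylated). Cold aqueous NaHCO3 eliminates HBr to the neutral p-quinone methide 4-[(2S,3S)-4-hydroxy-2-(hydroxymethyl)-3-(4-hydroxy-3-methoxybenzyl)butylidene]-2-methoxycyclohexa-2,5-dien-1-one F5, which the second aryl ring should not attack without acid. Intramolecular 1,6-addition of the primary hydroxyl then closes the ring to 16.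

**Further compounds**

F1 | step 9 | (4S,5S)-4,5-bis[4-(tert-butyldimethylsilyloxy)-3-methoxybenzyl]-2,2-dimethyl-1-oxa-2-silacyclohexane | C[Si]1(C)C[C@@H](Cc2ccc(O[Si](C)(C)C(C)(C)C)c(OC)c2)[C@H](Cc2ccc(O[Si](C)(C)C(C)(C)C)c(OC)c2)CO1
F2 | step 9 | (2S,3S)-2,3-bis(4-hydroxy-3-methoxybenzyl)butane-1,4-diol | OC[C@@H](Cc1ccc(O)c(OC)c1)[C@H](Cc1ccc(O)c(OC)c1)CO
F3 | step 11 | [(2R,3S,4S)-2-{3-methoxy-4-[(2R)-2-methylbutanoyloxy]phenyl}-4-{3-methoxy-4-[(2R)-2-methylbutanoyloxy]benzyl}tetrahydrofuran-3-yl]methyl (2R)-2-methylbutanoate | CC[C@@H](C)C(=O)OC[C@@H]1[C@H](Cc2ccc(OC(=O)[C@H](C)CC)c(OC)c2)CO[C@H]1c1ccc(OC(=O)[C@H](C)CC)c(OC)c1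
F4 | step 10 | (2S,3S)-2-[bromo(4-hydroxy-3-methoxyphenyl)methyl]-3-(4-hydroxy-3-methoxybenzyl)butane-1,4-diol, both epimers at the bromine-bearing carbon | OC[C@@H](C(Br)c1ccc(O)c(OC)c1)[C@H](Cc1ccc(O)c(OC)c1)CO
F5 | step 10 | 4-[(2S,3S)-4-hydroxy-2-(hydroxymethyl)-3-(4-hydroxy-3-methoxybenzyl)butylidene]-2-methoxycyclohexa-2,5-dien-1-one | OC[C@@H](C=C1C=CC(=O)C(OC)=C1)[C@H](Cc1ccc(O)c(OC)c1)CO
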